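(The numbers of this flask come from no measurement; the result is computed.)

At the charged amounts this flask loses 0.0426 of a free catalyst for each substrate converted, and I call this the loss ratio d, catalyst killed per substrate converted.

left-handed substrate 0.050 M; partner 2.00 equiv; free catalyst 10 mol%; right-handed substrate 0.050 M

    partner + free catalyst + left-handed substrate → free catalyst + left-handed product (k1 = 48.7 /M²/min)
    partner + free catalyst + right-handed substrate → free catalyst + right-handed product (k2 = 18.9 /M²/min)
    2 partner → homo dimer (k3 = 0.171 /M/min)
    partner + free catalyst → spent catalyst (k4 = 0.144 /M/min)

- free catalyst is single-handed; left-handed substrate and right-handed substrate are mirror images of each other, charged as a racemate, each of them at the stated concentration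
- a doubled species enters its step squared and goes two at a time
- charge of left-handed substrate (flask): 0.050 M

1. the form that holds most of the catalyst when 20% of the left-handed substrate and right-handed substrate together are converted (free catalyst / spent catalyst)
2. its share of the catalyst then
3. apparent order in partner when 20% of the left-handed substrate and right-handed substrate together are converted (percent change of the rate of making left-handed product for one percent more partner charged)

At the charge, a free catalyst turns left-handed substrate at 0.24 /min and right-handed substrate at 0.095 /min, and it dies at 0.014 /min; the third divided by the sum of the first two gives d. Partner and free catalyst stand as the same factor in the three steps, so they cancel from d. The homo dimer step uses partner 2.8 times as fast as the left-handed step at the start, but that drain of partner does not appear in d, so I can reckon against conversion instead of time.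

The asked conversion of 20% means 0.0200 M of substrate converted, and the catalyst charge is 0.00500 M, so the starting d, held constant, gives 17.0% spent catalyst. My objection is that d does not stay put, since the substrates thin, and the left-handed one, turned faster than the right-handed one, thins more. Taking the split at the charge, I put about 72.0% of the conversion as left-handed, which gives an estimated 0.0356 M of left-handed and 0.0444 M of right-handed substrate, and d comes to 0.0560. Taking the mean of the two values of d, I get 19.7% spent and 80.3% free. Since d holds no partner, it gives me no order in partner, and I put no number on that.

The forecast says free catalyst, at 80.6%, with an order of 1.37, on the ground that “Catalyst death and substrate conversion both run first order in partner and catalyst”. Its free share is higher than mine.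

The simulation gives free catalyst at 80.6%, with spent catalyst at 19.4% and an order in partner of 1.4. The flask reaches that conversion at 23.1 min, when it makes left-handed product at 3.09 × 10⁻⁴ M/min. At 50.0 min the flask holds 30.6% left-handed and 41.3% right-handed substrate, so d has reached 0.0634. The mean of this and the starting d, applied to the 0.0281 M converted, gives 29.8% of the catalyst lost, and the flask then holds spent catalyst at 29.1%.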